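Everything rests on making the aromatic ring of the dihydrobenzofuran last, by a Diels–Alder benzannulation. Positions C7a, C3a, C4 and C5 of that ring bear, in unbroken sequence, the ether oxygen O1, carbon C3, a phenol and the enone carbonyl; two oxygens meta to each other with a ketone ortho to one of them are exactly what an electron-rich diene oxygenated at one end (twice) and at the inner carbon delivers with a terminal alkynyl ketone. The diene is an enantiopure oxolane whose C7a carries an exocyclic CH2 and whose C3a carries a bis(silyloxy)methylidene group. With the styryl ynone it forms C6–C7 and C4–C5, silanol is expelled, and the chalcone core is complete.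

Key step: step 9

Remarks on the chemistry: the target SMILES encodes the (2S,3S) isomer, in which the C3 hydroxyl is trans to the hydroxyisopropyl group on C2; this isomer is taken as brosimacutin G. Ring atoms are named by benzofuran numbering (O1, C2, C3, C3a, C4 to C7, C7a), also for the oxolane atoms that become them.

Step 1
Reactants: 1 3-methylbut-2-en-1-ol
Product: 2 (R)-(3,3-dimethyloxiran-2-yl)methanol
Conditions: Ti(OiPr)4 (5 mol%), D-(−)-diisopropyl tartrate (6 mol%), anhydrous t-BuOOH (2 equiv), 4 Å molecular sieves, CH2Cl2, −20 °C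
Reagents that add atoms: tert-butyl hydroperoxide, CC(C)(C)OO
Why: Katsuki–Sharpless asymmetric epoxidation: the titanium tartrate complex binds the allylic alcohol and the hydroperoxide and delivers oxygen to one face of the alkene, D-(−)-tartrate giving the (R)-epoxy alcohol, the mirror image of the sense known for L-(+)-tartrate with 3,3-disubstituted primary allylic alcohols of the geraniol type.

Step 2
Reactants: 2 (R)-(3,3-dimethyloxiran-2-yl)methanol
Product: 3 (S)-3,3-dimethyloxirane-2-carbaldehyde
Conditions: IBX (1.3 equiv), EtOAc, 75 °C; cool, filter; filtrate used directly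
Reagents that add atoms: none
Why: Oxidation of the primary alcohol with a pentavalent iodine reagent stops at the aldehyde under neutral, water-free conditions, leaves the epoxide and its non-enolisable stereocentre unchanged (the descriptor changes from R to S only because CHO outranks the ring carbon), and lets the volatile, water-miscible aldehyde be carried on as a filtered solution.

Step 3
Reactants: 3 (S)-3,3-dimethyloxirane-2-carbaldehyde; 4 allyl 3-oxobutanoate
Product: 6 allyl (4S,5S)-4-hydroxy-5-(2-hydroxypropan-2-yl)-2-methyl-4,5-dihydrofuran-3-carboxylate, via aldol adduct 5 (not isolated)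
Conditions: K2CO3 (0.5 equiv), EtOAc/DMSO (3:1), 0 °C → rt
Reagents that add atoms: none
Why: Interrupted Feist–Bénary annulation: reversible aldol addition of the acetoacetate carbon to the aldehyde is followed by 5-exo-tet opening of the epoxide at its secondary carbon by the enolate oxygen, which inverts that carbon and fixes C5 as S, while the carbinol centre C4 is decided in the ring closure, where the transition state that places the hydroxyl trans to the departing Me2C–O arm avoids eclipsing, so that the trans (4S,5S) isomer should predominate and any cis isomer is removed by chromatography.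

Step 4
Reactants: 6 allyl (4S,5S)-4-hydroxy-5-(2-hydroxypropan-2-yl)-2-methyl-4,5-dihydrofuran-3-carboxylate
Product: 7 allyl (4S,5S)-2-methyl-4-(triethylsilyloxy)-5-[2-(triethylsilyloxy)propan-2-yl]-4,5-dihydrofuran-3-carboxylate
Conditions: Et3SiOTf (2.6 equiv), 2,6-lutidine (4 equiv), CH2Cl2, −78 → 0 °C
Reagents that add atoms: triethylsilyl trifluoromethanesulfonate, CC[Si](CC)(CC)OS(=O)(=O)C(F)(F)F
Why: Silylation with a silyl triflate and a hindered pyridine base converts the secondary and the tertiary hydroxyl into triethylsilyl ethers in one operation, the buffered low-temperature medium avoiding ionisation of the allylic carbinol and dehydration to the furan.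

Step 5
Reactants: 7 allyl (4S,5S)-2-methyl-4-(triethylsilyloxy)-5-[2-(triethylsilyloxy)propan-2-yl]-4,5-dihydrofuran-3-carboxylate
Product: 8 (4S,5S)-2-methyl-4-(triethylsilyloxy)-5-[2-(triethylsilyloxy)propan-2-yl]-4,5-dihydrofuran-3-carboxylic acid
Conditions: Pd(PPh3)4 (3 mol%), morpholine (3 equiv), THF, rt; pH 5 phosphate buffer wash
Reagents that add atoms: none
Why: Tsuji–Trost deallylation: zerovalent palladium ionises the allyl ester to a π-allyl complex and the carboxylate and morpholine takes up the allyl group, so that this hindered, deactivated vinylogous carbonate ester is cleaved under neutral conditions that leave the silyl ethers, the enol ether and both stereocentres unchanged.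

Step 6
Reactants: 8 (4S,5S)-2-methyl-4-(triethylsilyloxy)-5-[2-(triethylsilyloxy)propan-2-yl]-4,5-dihydrofuran-3-carboxylic acid
Product: 10 (4S,5S)-3-[bis(trimethylsilyloxy)methylidene]-2-methylidene-4-(triethylsilyloxy)-5-[2-(triethylsilyloxy)propan-2-yl]oxolane, via trimethylsilyl ester 9 (not isolated)
Conditions: Me3SiOTf (2.2 equiv), Et3N (4 equiv), Et2O, −20 → 0 °C; pentane, decant from the ammonium triflate, concentrate; used crude at once
Reagents that add atoms: trimethylsilyl trifluoromethanesulfonate, C[Si](C)(C)OS(=O)(=O)C(F)(F)F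
Why: Soft vinylogous enolisation by the silyl triflate and amine method used for silyloxydienes from β-oxy enoates: the acid is first silylated to ester 9, O-silylation of its carbonyl gives a bis(silyloxy)carbenium ion stabilised by O1, and the amine removes a proton from the 2-methyl group, so that no free dienolate arises that could expel the neighbouring silyloxy group and the stereocentres are not touched.

Step 7
Reactants: 11 4-(tert-butyldimethylsilyloxy)benzaldehyde; 12 diethyl {2-[methoxy(methyl)amino]-2-oxoethyl}phosphonate
Product: 13 (E)-3-[4-(tert-butyldimethylsilyloxy)phenyl]-N-methoxy-N-methylprop-2-enamide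
Conditions: NaH (1.1 equiv), THF, 0 °C → rt
Reagents that add atoms: none
Why: Horner–Wadsworth–Emmons olefination with a stabilised phosphonate anion gives the E-configured enamide through reversible addition and selective collapse of the anti oxaphosphetane, and the soft carbanion does not attack the aryl silyl ether.

Step 8
Reactants: 13 (E)-3-[4-(tert-butyldimethylsilyloxy)phenyl]-N-methoxy-N-methylprop-2-enamide; 14 ethynylmagnesium bromide
Product: 16 (E)-1-[4-(tert-butyldimethylsilyloxy)phenyl]pent-1-en-4-yn-3-one, via magnesium hemiaminal chelate 15 (not isolated)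
Conditions: THF, −20 → 0 °C; inverse quench into cold 1 M HCl
Reagents that add atoms: none
Why: Weinreb ketone synthesis: the Grignard reagent adds once to the N-methoxy-N-methylamide to give the magnesium-chelated tetrahedral intermediate 15, which collapses to the ynone only on the acidic quench, and the acid also protonates the released N,O-dimethylhydroxylamine and so keeps it from adding to the ynone.

Step 9
Reactants: 10 (4S,5S)-3-[bis(trimethylsilyloxy)methylidene]-2-methylidene-4-(triethylsilyloxy)-5-[2-(triethylsilyloxy)propan-2-yl]oxolane; 16 (E)-1-[4-(tert-butyldimethylsilyloxy)phenyl]pent-1-en-4-yn-3-one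
Product: 19 (E)-1-{(2S,3S)-4-hydroxy-3-(triethylsilyloxy)-2-[2-(triethylsilyloxy)propan-2-yl]-2,3-dihydro-1-benzofuran-5-yl}-3-[4-(tert-butyldimethylsilyloxy)phenyl]prop-2-en-1-one, via bis(trimethylsilyloxy) cycloadduct 17 (not isolated), via aryl trimethylsilyl ether 18 (not isolated)
Conditions: 10 (1.3 equiv), toluene, −20 °C → rt; then SiO2, wet CH2Cl2, rt
Reagents that add atoms: none
Why: The s-cis-locked, electron-rich diene adds to the ynone in a polar, strongly asynchronous Diels–Alder reaction in which C7, the methylene terminus that receives the donation of O1 and of both silyloxy groups, bonds to the unsubstituted alkyne carbon (C6–C7) and the ketene-acetal carbon C4 then bonds to the acyl-bearing carbon (C4–C5) to give the 4,7-dihydro adduct 17; 1,4-elimination of trimethylsilanol (H from C7, silyloxy from C4) aromatises it to 18, whose aryl O–Si bond next to the ketone is hydrolysed on moist silica to the hydrogen-bonded phenol 19. The closest known reaction type is the cycloaddition of 1,1-dioxy-3-oxy butadienes of the ketene-acetal class with acetylenic ketones and esters followed by loss of one oxygen substituent, which gives 2,4-dioxygenated aryl carbonyl compounds. The benzene ring is closed by an intermolecular [4+2] process, which in its stepwise limit is a Mukaiyama–Michael addition followed by 6-exo-trig attack of the allenolate carbon on the silyloxycarbenium carbon. No stereocentre is formed, and C2 and C3 lie outside the reacting π system and keep their configuration. The step needs regioselectivity (C7 to the alkyne terminus), which the matched polarity of the trioxygenated diene and the ynone secures, and chemoselectivity for the alkyne over the β-aryl enone, which the greater electrophilicity and smaller hindrance of the terminal ynone carbon and the donor aryl group on the styryl double bond secure. Because both acetal oxygens carry the same silyl group, the oxygen that stays on C4 ends as a free phenol whichever one is lost.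

Step 10
Reactants: 19 (E)-1-{(2S,3S)-4-hydroxy-3-(triethylsilyloxy)-2-[2-(triethylsilyloxy)propan-2-yl]-2,3-dihydro-1-benzofuran-5-yl}-3-[4-(tert-butyldimethylsilyloxy)phenyl]prop-2-en-1-one
Product: 20 brosimacutin G, (E)-1-[(2S,3S)-3,4-dihydroxy-2-(2-hydroxypropan-2-yl)-2,3-dihydro-1-benzofuran-5-yl]-3-(4-hydroxyphenyl)prop-2-en-1-one
Conditions: Bu4NF (4 equiv), AcOH (4 equiv), THF, 0 °C → rt
Reagents that add atoms: none
Why: Fluoride-induced desilylation, driven by Si–F bond formation, removes the two triethylsilyl ethers and the aryl tert-butyldimethylsilyl ether in an acetic-acid-buffered medium that avoids both base-induced cyclisation of the 2'-hydroxychalcone to a flavanone and acid-induced ionisation of the benzylic C3 alcohol, so that both stereocentres and the E double bond are kept.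

Compound list
1 | 3-methylbut-2-en-1-ol | CC(C)=CCO | starting material
2 | (R)-(3,3-dimethyloxiran-2-yl)methanol | CC1(C)O[C@@H]1CO | intermediate
3 | (S)-3,3-dimethyloxirane-2-carbaldehyde | CC1(C)O[C@@H]1C=O | intermediate
4 | allyl 3-oxobutanoate | CC(=O)CC(=O)OCC=C | starting material
5 | allyl (3S)-2-acetyl-3-[(2R)-3,3-dimethyloxiran-2-yl]-3-hydroxypropanoate (aldol adduct, C2 not defined) | CC1(C)O[C@@H]1[C@@H](O)C(C(C)=O)C(=O)OCC=C | intermediate (not isolated)
6 | allyl (4S,5S)-4-hydroxy-5-(2-hydroxypropan-2-yl)-2-methyl-4,5-dihydrofuran-3-carboxylate | CC(C)(O)[C@H]1OC(C)=C(C(=O)OCC=C)[C@@H]1O | intermediate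
7 | allyl (4S,5S)-2-methyl-4-(triethylsilyloxy)-5-[2-(triethylsilyloxy)propan-2-yl]-4,5-dihydrofuran-3-carboxylate | CC[Si](CC)(CC)OC(C)(C)[C@H]1OC(C)=C(C(=O)OCC=C)[C@@H]1O[Si](CC)(CC)CC | intermediate
8 | (4S,5S)-2-methyl-4-(triethylsilyloxy)-5-[2-(triethylsilyloxy)propan-2-yl]-4,5-dihydrofuran-3-carboxylic acid | CC[Si](CC)(CC)OC(C)(C)[C@H]1OC(C)=C(C(=O)O)[C@@H]1O[Si](CC)(CC)CC | intermediate
9 | trimethylsilyl (4S,5S)-2-methyl-4-(triethylsilyloxy)-5-[2-(triethylsilyloxy)propan-2-yl]-4,5-dihydrofuran-3-carboxylate | CC[Si](CC)(CC)OC(C)(C)[C@H]1OC(C)=C(C(=O)O[Si](C)(C)C)[C@@H]1O[Si](CC)(CC)CC | intermediate (not isolated)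
10 | (4S,5S)-3-[bis(trimethylsilyloxy)methylidene]-2-methylidene-4-(triethylsilyloxy)-5-[2-(triethylsilyloxy)propan-2-yl]oxolane | CC[Si](CC)(CC)OC(C)(C)[C@H]1OC(=C)C(=C(O[Si](C)(C)C)O[Si](C)(C)C)[C@@H]1O[Si](CC)(CC)CC | intermediate
11 | 4-(tert-butyldimethylsilyloxy)benzaldehyde | CC(C)(C)[Si](C)(C)Oc1ccc(C=O)cc1 | starting material
12 | diethyl {2-[methoxy(methyl)amino]-2-oxoethyl}phosphonate | CCOP(=O)(CC(=O)N(C)OC)OCC | starting material
13 | (E)-3-[4-(tert-butyldimethylsilyloxy)phenyl]-N-methoxy-N-methylprop-2-enamide | CON(C)C(=O)/C=C/c1ccc(O[Si](C)(C)C(C)(C)C)cc1 | intermediate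
14 | ethynylmagnesium bromide | C#C[Mg]Br | starting material
15 | bromomagnesium (E)-1-[4-(tert-butyldimethylsilyloxy)phenyl]-3-[methoxy(methyl)amino]pent-1-en-4-yn-3-olate | C#CC(O[Mg]Br)(N(C)OC)/C=C/c1ccc(O[Si](C)(C)C(C)(C)C)cc1 | intermediate (not isolated)
16 | (E)-1-[4-(tert-butyldimethylsilyloxy)phenyl]pent-1-en-4-yn-3-one | C#CC(=O)/C=C/c1ccc(O[Si](C)(C)C(C)(C)C)cc1 | intermediate
17 | (E)-1-{(2S,3S)-4,4-bis(trimethylsilyloxy)-3-(triethylsilyloxy)-2-[2-(triethylsilyloxy)propan-2-yl]-2,3,4,7-tetrahydro-1-benzofuran-5-yl}-3-[4-(tert-butyldimethylsilyloxy)phenyl]prop-2-en-1-one | CC[Si](CC)(CC)OC(C)(C)[C@H]1OC2=C([C@@H]1O[Si](CC)(CC)CC)C(O[Si](C)(C)C)(O[Si](C)(C)C)C(C(=O)/C=C/c1ccc(O[Si](C)(C)C(C)(C)C)cc1)=CC2 | intermediate (not isolated)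
18 | (E)-1-{(2S,3S)-3-(triethylsilyloxy)-2-[2-(triethylsilyloxy)propan-2-yl]-4-(trimethylsilyloxy)-2,3-dihydro-1-benzofuran-5-yl}-3-[4-(tert-butyldimethylsilyloxy)phenyl]prop-2-en-1-one | CC[Si](CC)(CC)OC(C)(C)[C@H]1Oc2ccc(C(=O)/C=C/c3ccc(O[Si](C)(C)C(C)(C)C)cc3)c(O[Si](C)(C)C)c2[C@@H]1O[Si](CC)(CC)CC | intermediate (not isolated)
19 | (E)-1-{(2S,3S)-4-hydroxy-3-(triethylsilyloxy)-2-[2-(triethylsilyloxy)propan-2-yl]-2,3-dihydro-1-benzofuran-5-yl}-3-[4-(tert-butyldimethylsilyloxy)phenyl]prop-2-en-1-one | CC[Si](CC)(CC)OC(C)(C)[C@H]1Oc2ccc(C(=O)/C=C/c3ccc(O[Si](C)(C)C(C)(C)C)cc3)c(O)c2[C@@H]1O[Si](CC)(CC)CC | intermediate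
20 | brosimacutin G, (E)-1-[(2S,3S)-3,4-dihydroxy-2-(2-hydroxypropan-2-yl)-2,3-dihydro-1-benzofuran-5-yl]-3-(4-hydroxyphenyl)prop-2-en-1-one | CC(C)(O)[C@H]1Oc2ccc(C(=O)/C=C/c3ccc(O)cc3)c(O)c2[C@@H]1O | target

Total step count: 10. Longest linear sequence: 8 steps (steps 1 to 6, 9 and 10); steps 7 and 8 make the ynone arm.

Steps most likely to fail

Step 9. The diene may add to the β-aryl enone carbon instead of the alkyne, the cross-conjugated enynone may oligomerise, or the first C–C bond may form without ring closure when silyl transfer to the allenolate outruns attack on C4. The fallback sets out from 10 and moves the chalcone arm behind the benzannulation. Compound 10 is combined under the conditions of step 9 with commercial but-3-yn-2-one, an alkynyl ketone without a second acceptor site. This should give, through the cycloadduct F3 and the aryl trimethylsilyl ether F4, the methyl ketone F5. Claisen–Schmidt condensation of F5 with 4-hydroxybenzaldehyde (KOH, EtOH, rt) then builds the E-enone and gives the bis(triethylsilyl) chalcone F6; partial loss of a triethylsilyl group here would be of no consequence. Desilylation of F6 under the conditions of step 10 brings the fallback back to the route at 20.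

Step 6. Under the Lewis-acidic silylating medium the C3 silyloxy group may ionise or be eliminated, with collapse to the aromatic furan, or silylation at the methyl group may stay incomplete. The fallback sets out from 8 and replaces electrophile-driven enolisation by kinetic deprotonation in a triflate-free medium. The silyl ester 9 is prepared on its own (Me3SiCl, Et3N, pentane, filtration under argon). It is then deprotonated at the 2-methyl group with LiN(iPr)2 in THF at −78 °C in the presence of Me3SiCl, so that the dienolate is silylated on oxygen as fast as it forms. After removal of LiCl with pentane the fallback returns to the route at 10.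

Step 3. Facial selectivity at the carbinol carbon may be poor or reversed, so that the cis isomer predominates. The fallback sets out from 3 and 4 and corrects the centre afterwards. The annulation is run as in step 3 and the cis isomer, allyl (4R,5S)-4-hydroxy-5-(2-hydroxypropan-2-yl)-2-methyl-4,5-dihydrofuran-3-carboxylate F1, is collected. Mitsunobu inversion of its secondary alcohol with 4-nitrobenzoic acid (PPh3, diisopropyl azodicarboxylate, THF, 0 °C; the tertiary alcohol does not react) gives the trans 4-nitrobenzoate F2. Transesterification of F2 with K2CO3 in allyl alcohol at 0 °C releases the trans diol and returns to the route at 6.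

Further compounds
F1 | step 3 | allyl (4R,5S)-4-hydroxy-5-(2-hydroxypropan-2-yl)-2-methyl-4,5-dihydrofuran-3-carboxylate | CC(C)(O)[C@H]1OC(C)=C(C(=O)OCC=C)[C@H]1O
F2 | step 3 | allyl (4S,5S)-5-(2-hydroxypropan-2-yl)-2-methyl-4-(4-nitrobenzoyloxy)-4,5-dihydrofuran-3-carboxylate | CC(C)(O)[C@H]1OC(C)=C(C(=O)OCC=C)[C@@H]1OC(=O)c1ccc(cc1)[N+](=O)[O-]
F0 | step 6 | none | none
F3 | step 9 | 1-{(2S,3S)-4,4-bis(trimethylsilyloxy)-3-(triethylsilyloxy)-2-[2-(triethylsilyloxy)propan-2-yl]-2,3,4,7-tetrahydro-1-benzofuran-5-yl}ethan-1-one | CC[Si](CC)(CC)OC(C)(C)[C@H]1OC2=C([C@@H]1O[Si](CC)(CC)CC)C(O[Si](C)(C)C)(O[Si](C)(C)C)C(C(C)=O)=CC2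
F4 | step 9 | 1-{(2S,3S)-3-(triethylsilyloxy)-2-[2-(triethylsilyloxy)propan-2-yl]-4-(trimethylsilyloxy)-2,3-dihydro-1-benzofuran-5-yl}ethan-1-one | CC[Si](CC)(CC)OC(C)(C)[C@H]1Oc2ccc(C(C)=O)c(O[Si](C)(C)C)c2[C@@H]1O[Si](CC)(CC)CC
F5 | step 9 | 1-{(2S,3S)-4-hydroxy-3-(triethylsilyloxy)-2-[2-(triethylsilyloxy)propan-2-yl]-2,3-dihydro-1-benzofuran-5-yl}ethan-1-one | CC[Si](CC)(CC)OC(C)(C)[C@H]1Oc2ccc(C(C)=O)c(O)c2[C@@H]1O[Si](CC)(CC)CC
F6 | step 9 | (E)-1-{(2S,3S)-4-hydroxy-3-(triethylsilyloxy)-2-[2-(triethylsilyloxy)propan-2-yl]-2,3-dihydro-1-benzofuran-5-yl}-3-(4-hydroxyphenyl)prop-2-en-1-one | CC[Si](CC)(CC)OC(C)(C)[C@H]1Oc2ccc(C(=O)/C=C/c3ccc(O)cc3)c(O)c2[C@@H]1O[Si](CC)(CC)CC
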